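**Plan**
1. Retrosynthesis: the oxolane is cut at C3–C4 and O1–C2 (and at C3–Cl) into oxirane 9, dienyl iodide 14 and an electrophilic chlorine. Oxirane 9 goes back through its tertiary C–Br bond and an epoxide to prenyl acetate 1; diene 14 goes back through its two C=C bonds to prop-2-yn-1-ol 10.
2. Enabling feature: O1–C5–C4 of the ring is an opened terminal oxirane (C4 electrophilic, O1 nucleophilic). C3(Cl)/C2(O) is the anti adduct of Cl+ and O1 across the C2=C3 bond of a (Z)-1,3-diene whose tertiary allylic C2 accepts oxygen.
3. Forward: two fragments (6 and 3 steps) are joined at C4–C3 by strain-releasing epoxide opening. The only ring, the oxolane, then closes at O1–C2 in the same flask (three components: epoxide, dienylmagnesium, Cl+).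
4. Stereochemistry: C5 and the side-chain C–Br carbon come from Sharpless epoxidation plus invertive bromide opening. C2 and C3 come from the Z alkene geometry (anti addition) with face control by C5. The E-bromoalkene comes from Takai olefination.

Key step: step 10

Remark: locants O1, C2 (methyl, bromoethenyl), C3 (Cl), C4, C5 (side chain) refer to the oxolane of the target, read from the SMILES as (2S,3S,5S) with a (2S) side chain; Cl, bromoethenyl and side chain lie on one face.

Step 1
Reactants: 1 3-methylbut-2-en-1-yl acetate (prenyl acetate)
Product: 2 (2E)-4-hydroxy-3-methylbut-2-en-1-yl acetate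
Conditions: SeO2 (cat.), t-BuOOH, CH2Cl2, rt
Reagents that add atoms: tert-butyl hydroperoxide, CC(C)(C)OO
Why: Riley allylic oxidation (ene reaction, then [2,3]-sigmatropic shift) should hydroxylate only the methyl group trans to the chain of the trisubstituted alkene, which fixes the E geometry.

Step 2
Reactants: 2 (2E)-4-hydroxy-3-methylbut-2-en-1-yl acetate
Product: 4 (2E)-4-chloro-3-methylbut-2-en-1-yl acetate, via allylic mesylate 3 (not isolated)
Conditions: MsCl, LiCl, 2,4,6-collidine, DMF, 0 °C
Reagents that add atoms: lithium chloride, [Li+].[Cl-]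
Why: sulfonylation followed by SN2 displacement with chloride at the primary allylic carbon (chlorination of an allylic alcohol without transposition) should keep the E alkene.

Step 3
Reactants: 4 (2E)-4-chloro-3-methylbut-2-en-1-yl acetate
Product: 5 (2E)-4-chloro-3-methylbut-2-en-1-ol
Conditions: i-Bu2AlH, CH2Cl2, −78 °C; aq. potassium sodium tartrate
Reagents that add atoms: none
Why: reductive cleavage of the acetate by an aluminium hydride at low temperature should free the alcohol and leave the allylic chloride untouched.

Step 4
Reactants: 5 (2E)-4-chloro-3-methylbut-2-en-1-ol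
Product: 6 [(2S,3R)-3-(chloromethyl)-3-methyloxiran-2-yl]methanol
Conditions: Ti(OiPr)4 (cat.), L-(+)-diisopropyl tartrate (cat.), t-BuOOH, 4 Å MS, CH2Cl2, −20 °C
Reagents that add atoms: tert-butyl hydroperoxide, CC(C)(C)OO
Why: Sharpless asymmetric epoxidation; L-(+)-tartrate should deliver oxygen to the same face as with geraniol, which for this E-allylic alcohol means the (2S,3R) epoxide, so C5 of the target is set and the side-chain carbon is set in latent form.

Step 5
Reactants: 6 [(2S,3R)-3-(chloromethyl)-3-methyloxiran-2-yl]methanol
Product: 7 (2S,3S)-3-bromo-4-chloro-3-methylbutane-1,2-diol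
Conditions: MgBr2·OEt2, Et2O, −20 → 0 °C
Reagents that add atoms: magnesium bromide, [Mg+2].[Br-].[Br-]
Why: Lewis-acid-assisted halide opening of a 2,3-epoxy alcohol; the magnesium chelate should direct bromide to the tertiary C3 with inversion (borderline SN2) while C2 keeps its C–O bond, which creates the tertiary bromide stereocentre.

Step 6
Reactants: 7 (2S,3S)-3-bromo-4-chloro-3-methylbutane-1,2-diol
Product: 9 (2S)-2-[(2S)-2-bromo-1-chloropropan-2-yl]oxirane, via hydroxy triflate 8 (not isolated)
Conditions: Tf2O, 2,6-lutidine, CH2Cl2, −78 → 0 °C
Reagents that add atoms: none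
Why: selective sulfonylation of the primary hydroxyl and 3-exo-tet displacement by the neighbouring secondary hydroxyl (diol-to-epoxide conversion); the triflate is a far better leaving group than the tertiary bromide and the medium is only weakly basic, so closure onto C–Br should not compete, and no bond to a stereocentre is broken.

Step 7
Reactants: 10 prop-2-yn-1-ol
Product: 12 (2Z)-3-iodo-2-methylprop-2-en-1-ol, via alkenylmagnesium alkoxide 11 (not isolated)
Conditions: MeMgBr, CuI (cat.), THF, −10 °C → rt; then I2, −78 → 0 °C
Reagents that add atoms: methylmagnesium bromide, C[Mg]Br; iodine, II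
Why: copper-catalysed anti-carbomagnesiation of a propargylic alkoxide gives the five-membered chelated alkenylmagnesium with Mg cis to CH2O, and iodinolysis with retention fixes the Z geometry.

Step 8
Reactants: 12 (2Z)-3-iodo-2-methylprop-2-en-1-ol
Product: 13 (2Z)-3-iodo-2-methylprop-2-enal
Conditions: MnO2, CH2Cl2, rt
Reagents that add atoms: none
Why: neutral oxidation of an allylic alcohol; the aldehyde should be used at once so that the Z alkene does not isomerise.

Step 9
Reactants: 13 (2Z)-3-iodo-2-methylprop-2-enal
Product: 14 (1Z,3E)-4-bromo-1-iodo-2-methylbuta-1,3-diene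
Conditions: CrBr2, CHBr3, THF, 0 °C → rt
Reagents that add atoms: bromoform, BrC(Br)Br
Why: Takai olefination; the geminal dichromium species adds to the aldehyde and eliminates to the E-bromoalkene, the bromide salt of divalent chromium avoids bromide/chloride exchange, and the alkenyl iodide is inert to divalent chromium in the absence of nickel.

Step 10
Reactants: 14 (1Z,3E)-4-bromo-1-iodo-2-methylbuta-1,3-diene; 9 (2S)-2-[(2S)-2-bromo-1-chloropropan-2-yl]oxirane
Product: 18 (2S,3S,5S)-2-[(E)-2-bromoethenyl]-5-[(2S)-2-bromo-1-chloropropan-2-yl]-3-chloro-2-methyloxolane, via dienylmagnesium chloride 15 (not isolated), via magnesium alkoxide 16 (not isolated), via bromohydrin 17 (not isolated)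
Conditions: i-PrMgCl·LiCl, THF, 0 °C; CuCl (10 mol %), 9, −40 → −20 °C; then (CF3)2CHOH, NCS, CH2Cl2, −40 → 0 °C
Reagents that add atoms: N-chlorosuccinimide, O=C1CCC(=O)N1Cl
Why: Proposed new method: a one-flask three-component annulation in which iodine–magnesium exchange (C–I far faster than C–Br, Z geometry retained) gives 15, whose CuCl-catalysed SN2 attack on the CH2 of oxirane 9 (strain release) forms C4–C3 and sets free the C5 alkoxide 16; hexafluoroisopropanol protonates 16 to 17 and activates NCS, Cl+ adds to C3 of the diene, and the C5 hydroxyl captures the resulting chloronium/tertiary allyl cation at C2 to form O1–C2. The closest known reaction types are the copper-catalysed opening of terminal epoxides by alkenyl Grignard reagents and the 5-endo halo-etherification of homoallylic alcohols with iodine or N-halosuccinimides; running them in sequence in one flask, with the epoxide as a C–C–O unit, is the untested part, and it should work because the first stage leaves only chloride salts (iodine stays bound in 2-iodopropane), which cannot turn NCS into a bromonium or iodonium source. The oxolane closes in a formally 5-endo-trig mode, favoured here because the activated alkene is attacked at its tertiary, allylically stabilised carbon C2. C2 and C3 are created together by anti addition of Cl and O across the (Z)-C2=C3 bond, so Cl ends trans to methyl and cis to the bromoethenyl group, and the face is chosen by C5 through an envelope transition state that places Cl cis to the C5 side chain, the outcome known for iodocyclisations of both E and Z homoallylic alcohols. The step needs chlorination at C3 and not at the bromoethenyl end (C3 is the electron-rich terminus of a trisubstituted alkene, the other alkene carries bromine), and it needs the tertiary bromide to survive, which low temperature, a weakly basic Grignard reagent and the acidic quench before chlorination should secure.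

**Compound list**
1 | 3-methylbut-2-en-1-yl acetate (prenyl acetate) | CC(=O)OCC=C(C)C | starting material
2 | (2E)-4-hydroxy-3-methylbut-2-en-1-yl acetate | CC(=O)OC/C=C(\C)CO | intermediate
3 | (2E)-4-[(methanesulfonyl)oxy]-3-methylbut-2-en-1-yl acetate | CC(=O)OC/C=C(\C)COS(C)(=O)=O | intermediate (not isolated)
4 | (2E)-4-chloro-3-methylbut-2-en-1-yl acetate | CC(=O)OC/C=C(\C)CCl | intermediate
5 | (2E)-4-chloro-3-methylbut-2-en-1-ol | OC/C=C(\C)CCl | intermediate
6 | [(2S,3R)-3-(chloromethyl)-3-methyloxiran-2-yl]methanol | OC[C@@H]1O[C@@]1(C)CCl | intermediate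
7 | (2S,3S)-3-bromo-4-chloro-3-methylbutane-1,2-diol | OC[C@H](O)[C@](C)(Br)CCl | intermediate
8 | (2S,3S)-3-bromo-4-chloro-2-hydroxy-3-methylbutyl trifluoromethanesulfonate | FC(F)(F)S(=O)(=O)OC[C@H](O)[C@](C)(Br)CCl | intermediate (not isolated)
9 | (2S)-2-[(2S)-2-bromo-1-chloropropan-2-yl]oxirane | C1O[C@@H]1[C@](C)(Br)CCl | intermediate
10 | prop-2-yn-1-ol | C#CCO | starting material
11 | bromomagnesium (2Z)-3-(bromomagnesio)-2-methylprop-2-en-1-olate | Br[Mg]/C=C(/C)CO[Mg]Br | intermediate (not isolated)
12 | (2Z)-3-iodo-2-methylprop-2-en-1-ol | I/C=C(/C)CO | intermediate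
13 | (2Z)-3-iodo-2-methylprop-2-enal | I/C=C(/C)C=O | intermediate
14 | (1Z,3E)-4-bromo-1-iodo-2-methylbuta-1,3-diene | I/C=C(/C)\C=C\Br | intermediate
15 | [(1Z,3E)-4-bromo-2-methylbuta-1,3-dien-1-yl]magnesium chloride | Cl[Mg]/C=C(/C)\C=C\Br | intermediate (not isolated)
16 | chloromagnesium (2S,3S,5Z,7E)-2,8-dibromo-1-chloro-2,6-dimethylocta-5,7-dien-3-olate | Br/C=C/C(C)=C\C[C@H](O[Mg]Cl)[C@](C)(Br)CCl | intermediate (not isolated)
17 | (2S,3S,5Z,7E)-2,8-dibromo-1-chloro-2,6-dimethylocta-5,7-dien-3-ol | Br/C=C/C(C)=C\C[C@H](O)[C@](C)(Br)CCl | intermediate (not isolated)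
18 | (2S,3S,5S)-2-[(E)-2-bromoethenyl]-5-[(2S)-2-bromo-1-chloropropan-2-yl]-3-chloro-2-methyloxolane | C[C@@](Br)(CCl)[C@@H]1C[C@H](Cl)[C@](C)(/C=C/Br)O1 | target

**Step count and risks**
Total steps: 10. Longest linear sequence: 7 (steps 1–6, then step 10); the diene fragment takes 3 steps (7–9).

Steps most likely to fail:

Step 10. In the organometallic stage the magnesium alkoxide may close onto the tertiary carbon with loss of bromide, or the Grignard reagent may cause elimination. In the chlorination stage the allyl cation may rotate before capture (loss of anti stereospecificity), facial selectivity may be poor, or residual halide may divert the electrophile. The fallback uses known chemistry, keeps bromide away from the organometallic step, and makes each bond in a separate isolated step. It sets out from 6 and uses 14. Epoxy alcohol 6 is converted with Tf2O/2,6-lutidine at −78 °C into [(2S,3R)-3-(chloromethyl)-3-methyloxiran-2-yl]methyl trifluoromethanesulfonate F1. Copper-catalysed displacement of the triflate by dienylmagnesium chloride 15 (made from 14 as in step 10; CuCl cat., THF, −78 °C) gives (2R,3S)-3-[(2Z,4E)-5-bromo-3-methylpenta-2,4-dien-1-yl]-2-(chloromethyl)-2-methyloxirane F2. MgBr2·OEt2 opens F2 at the tertiary carbon with inversion, and the route is rejoined at bromohydrin 17, now isolated and purified. Compound 17 is then cyclised to 18 with NCS in (CF3)2CHOH/CH2Cl2 as a separate 5-endo chloroetherification.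

Step 6. The secondary hydroxyl may displace the tertiary bromide instead of the triflate (return to a trisubstituted epoxide), or the small, halide-rich epoxide may be lost or rearrange on isolation. The fallback makes no terminal epoxide and sets out from 7. One-pot treatment with Tf2O and then Et3SiOTf (2,6-lutidine, CH2Cl2, −78 °C) gives (2S,3S)-3-bromo-4-chloro-3-methyl-2-[(triethylsilyl)oxy]butyl trifluoromethanesulfonate F3. Copper-catalysed coupling with 15 (CuCl cat., THF, −78 °C) gives triethyl{[(2S,3S,5Z,7E)-2,8-dibromo-1-chloro-2,6-dimethylocta-5,7-dien-3-yl]oxy}silane F4. HF·pyridine removes the silyl group, and the route is rejoined at 17, which is cyclised to 18 with NCS as a separate step.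

Step 5. Bromide may attack the secondary carbon, or the Lewis acid may trigger a hydride shift to a carbonyl compound instead of invertive opening at the tertiary carbon. The fallback changes the order of events so that neither a free diol nor a chelating Lewis acid is involved, and it sets out from 6. Tosylation (TsCl, Et3N, DMAP cat., CH2Cl2) gives [(2S,3R)-3-(chloromethyl)-3-methyloxiran-2-yl]methyl 4-methylbenzenesulfonate F5. Anhydrous HBr in CH2Cl2 at −78 °C opens the protonated epoxide at the tertiary carbon to give (2S,3S)-3-bromo-4-chloro-2-hydroxy-3-methylbutyl 4-methylbenzenesulfonate F6. K2CO3 in MeOH at 0 °C closes F6 to the terminal epoxide, and the route is rejoined at 9; closure onto the bromide would only return F5, which is resubmitted.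

**Further compounds**
F1 | step 10 | [(2S,3R)-3-(chloromethyl)-3-methyloxiran-2-yl]methyl trifluoromethanesulfonate | FC(F)(F)S(=O)(=O)OC[C@@H]1O[C@@]1(C)CCl
F2 | step 10 | (2R,3S)-3-[(2Z,4E)-5-bromo-3-methylpenta-2,4-dien-1-yl]-2-(chloromethyl)-2-methyloxirane | Br/C=C/C(C)=C\C[C@@H]1O[C@@]1(C)CCl
F3 | step 6 | (2S,3S)-3-bromo-4-chloro-3-methyl-2-[(triethylsilyl)oxy]butyl trifluoromethanesulfonate | FC(F)(F)S(=O)(=O)OC[C@H](O[Si](CC)(CC)CC)[C@](C)(Br)CCl
F4 | step 6 | triethyl{[(2S,3S,5Z,7E)-2,8-dibromo-1-chloro-2,6-dimethylocta-5,7-dien-3-yl]oxy}silane | Br/C=C/C(C)=C\C[C@H](O[Si](CC)(CC)CC)[C@](C)(Br)CCl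
F5 | step 5 | [(2S,3R)-3-(chloromethyl)-3-methyloxiran-2-yl]methyl 4-methylbenzenesulfonate | Cc1ccc(cc1)S(=O)(=O)OC[C@@H]1O[C@@]1(C)CCl
F6 | step 5 | (2S,3S)-3-bromo-4-chloro-2-hydroxy-3-methylbutyl 4-methylbenzenesulfonate | Cc1ccc(cc1)S(=O)(=O)OC[C@H](O)[C@](C)(Br)CCl
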